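Reciprocal molar is the unit of the quantity I need, since my decision for the next run is whether to wait longer or to charge more reagent, and I want the readings to answer that.

| flask | substrate | reagent | remark | time |
|---|---|---|---|---|
| teal | 0.25 M | 0.237 M | the very flask that is asked about, followed so far |  |
| green | 0.25 M | 0.12 M | run made earlier |  |
| flask | 0.25 M | 0.237 M |  | 3.0 h |

teal run (percent of the substrate charged)

| time / min | substrate / % | product / % |
|---|---|---|
| 3.00 | 24 | 1 |
| 5.00 | 13 | 5 |
| 8.00 | 11 | 6 |
| 12.0 | 8 | 8 |
| 20.0 | 8 | 10 |
| 40.0 | 8 | 14 |

green run (percent of the substrate charged)

| time / h | substrate / % | product / % |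
|---|---|---|
| 0.500 | 8 | 7 |
| 1.00 | 6 | 5 |
| 1.50 | 7 | 6 |
| 2.00 | 6 | 8 |
| 2.50 | 8 | 7 |
| 3.00 | 8 | 7 |

(standard deviation of a reading: 1.5 percentage points)

* at 3.0 h, what has stopped the reaction, if anything has (forward and back rates have come level / the reagent has run out first / it is still moving / all of the substrate has reacted)
* share of the substrate used up at 3.0 h
* product at 3.0 h, in percent of the substrate charged

- what has gone from substrate into another species counts as reacted, even if it can come back
- the reaction counts as stopped when no species that holds the substrate changes by six tenths of a point or more over the second half of the time

Substrate reads 8% by 12.0 min in the teal run and 8% at the end of the green run, though teal has twice the reagent. So I take that fast step as done and call the pool p whatever was charged and is not product, in any form. Green's product y shows no trend from 0.500 h to 3.00 h, and its 6 readings average 6.67%. Assuming one reagent per product, the free reagent b is 0.103 M. Then y/(p·b) comes to H = 0.691 M⁻¹. This holding ratio, product over pool per molar of free reagent, is an apparent equilibrium constant, read from points with a scatter of 1.5 percentage points each.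

For the teal flask I hold H and let b fall as y rises. The quadratic gives y = 12.5%, with reagent at 86.9% of its charge. I therefore expect level rates and, from the substrate floor, 92.0% used. My decision is to stop waiting and charge more reagent.

The forecast says forward and back rates have come level, 92% and 15%, holding that the “plateau should therefore scale with reagent”. My product figure is lower, and I commit to it.

The flask gives forward and back rates have come level, 93.3% used and 12.4% product, so the forecast holds within its margins. With all else held, the product answer has moved by 5 points at a reagent charge of 0.135 M below the present one or 0.350 M above it.

    reagent + intermediate C ⇌ product (K = 2.00 M⁻¹, k = 0.00780 M⁻¹ s⁻¹)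
    substrate ⇌ intermediate B (K = 2.80, k = 0.00190 s⁻¹)
    intermediate A ⇌ intermediate C (K = 0.940, k = 0.00210 s⁻¹)
    substrate ⇌ intermediate A (K = 4.80, k = 0.00890 s⁻¹)

The slowest mode of the whole flask, as it stands at 3.00 h, has a half-life of 0.293 h, and the asked 3.0 h is ten times that. The flask's own H is 0.688 M⁻¹, and green's H, applied to a neighbour charged with 0.59 M of reagent, gives 26.6% against the 26.5% that neighbour holds.

The readings were computed with made-up constants; the scatter is artificial.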